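All runs were computed for an exercise.

Amounts first: each flask is read at its asked time, so what counts is how much target has built up by then, and the noon run shows how much each minute adds.

| flask | starting material | protic impurity | remark | time |
|---|---|---|---|---|
| noon | 0.055 M | 1 mM | run made earlier |  |
| south-east | 0.015 M | 0.500 mM |  | 10 min |
| east | 0.050 M | 1.00 mM |  | 5.0 min |

noon run (percent of the starting material charged)

| time / min | target / % | starting material / % |
|---|---|---|
| 0.500 | 12 | 76 |
| 1.00 | 23 | 60 |
| 1.50 | 33 | 53 |
| 2.00 | 40 | 44 |
| 2.50 | 48 | 40 |
| 3.00 | 51 | 38 |

(readings scatter by 1.5 percentage points)

- the numbers in the tables scatter with a standard deviation of 1.5 percentage points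
- what may be going on: starting material + protic impurity -> quenched substrate; target <-> isomer of the product; isomer of the product <-> starting material; starting material <-> target; target -> over-reaction product
- no earlier run changes the charge of protic impurity; that part of a forecast is a guess

1. which of the two ends with the higher amount of target, in percent of the starting material charged ("neither" if they lie within 2 percentage points) (south-east / east / neither)
2. target at the end, in percent of the starting material charged, south-east
3. target at the end, in percent of the starting material charged, east

Read the target column in steps of a minute, starting from nothing. The first minute adds 23 percentage points, the next 17 points, the last 11 points. Each gain falls short of the one before by about 6 points, though a gain between two readings scatters by about 2.1 points.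

Continue that fall. The gain at the last reading is about 8 points a minute, and it reaches zero at 4.33 min, when the target stands at 56.3 %. Call this the ceiling, the level at which the minute gain of target has fallen to zero; it is a reading and carries the scatter.

My own reckoning follows. East, with a charge close to noon's, is read at 5.0 min and south-east at 10 min, both later than the ceiling's time. So I expect both near the ceiling and answer neither, provided dilution leaves the pace of south-east unchanged, which the noon run cannot show. The protic impurity is the limiting reagent of the quench. Taken one for one, it claims 3.33 % of the starting material in south-east and 2.00 % in east, a gap of 1.3 points.

The forecast differs: it says south-east, with 72 % for south-east and 63 % for east. Its ground for south-east: “South-east runs twice as long and, if first order, is not slowed by dilution.”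

The simulation gives neither, with 59.2 % in south-east and 58.8 % in east.

    starting material + protic impurity → quenched substrate (k = 210 M⁻¹ min⁻¹)
    target ⇌ isomer of the product (K = 0.130, k = 0.270 min⁻¹)
    isomer of the product ⇌ starting material (k = 1.70 min⁻¹)
    starting material ⇌ target (K = 2.80, k = 0.0740 min⁻¹)
    target → over-reaction product (k = 0.0150 min⁻¹)

South-east held 58.1 % of target at 5.00 min and gained 1.2 points by 10.0 min. East ended 2.5 points above the ceiling of 56.3 %. East read at 20 min, long past the ceiling's time, holds 54.6 % of target, 1.7 points under the ceiling.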